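**Retrosynthetic overview**

1. Locants: ring A is C1 (butanoyl), C2 (CH3), C3 (CH2 bridge), C4 (OCH3), C5 (CH3), C6 (OH); ring B is C1' (bridge), C2'/C4'/C6' (OH), C3' (CH3), C5' (butanoyl). The strategy rests on the C4–C5–C6 triad of ring A, a 2-methyl-1,3-dioxygenated unit that is a 2-methylcyclohexane-1,3-dione one dehydrogenation below the arene, so the neighbouring C2 and C3 can be made as sp3 carbons by conjugate addition.
2. End game: the target comes from its tris-benzyl ether by hydrogenolysis; both butanoyl groups come from formyl groups placed in one Vilsmeier step at C1 (ring A) and C5' (ring B); the C1 carbonyl ties up O6–H so that only O4 is methylated.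
3. Ring A (the only ring formed; ring B is bought as 2-methylphloroglucinol): the resorcinol comes from the saturated 1,3-dione by dehydrogenation, and the dione from a δ-keto ester by Claisen closure of C4–C5.
4. The δ-keto ester comes from a Mukaiyama–Michael addition (C2–C3 bond) of the silyl ketene acetal of methyl 3-arylpropanoate to (E)-hex-4-en-3-one; the propanoate comes from the ring B aldehyde by Horner–Wadsworth–Emmons olefination and conjugate reduction.

Key step: step 6

Assumption: the target is achiral, so the sp3 centres that appear in 10–13 and 18 are carried as racemic diastereomer mixtures and are erased in steps 7 and 11; 11–13 are drawn as the racemic diastereomer that corresponds to the trans dione, while 9, 10 and 18 are written without descriptors.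

**Route**

Step 1
Reactants: 1 2-methylphloroglucinol
Product: 3 2,4,6-trihydroxy-3-methylbenzaldehyde, via aryl-iminium chloride 2 (not isolated)
Conditions: POCl3 (1.1 equiv), DMF, EtOAc, 0 °C to rt; then H2O, 60 °C
Reagents that add atoms: N,N-dimethylformamide CN(C)C=O; water O
Why: Vilsmeier–Haack formylation, in which the chloroiminium ion from DMF and POCl3 should attack one of the two equivalent free positions of the strongly activated triol and the deactivating iminium group of 2 should prevent a second substitution before hydrolysis.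

Step 2
Reactants: 3 2,4,6-trihydroxy-3-methylbenzaldehyde
Product: 4 2,4,6-tris(benzyloxy)-3-methylbenzaldehyde
Conditions: BnBr (3.6 equiv), K2CO3, DMF, 60 °C
Reagents that add atoms: benzyl bromide BrCc1ccccc1
Why: Williamson ether synthesis; the formyl group lowers the carbon nucleophilicity of the ring so that O-benzylation should prevail over C-benzylation, and excess reagent with warming should also alkylate the two hydrogen-bonded ortho hydroxyls.

Step 3
Reactants: 4 2,4,6-tris(benzyloxy)-3-methylbenzaldehyde; 5 trimethyl phosphonoacetate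
Product: 6 methyl (E)-3-[2,4,6-tris(benzyloxy)-3-methylphenyl]prop-2-enoate
Conditions: NaH, THF, 0 °C to rt
Reagents that add atoms: none
Why: Horner–Wadsworth–Emmons olefination; the stabilised phosphonate anion adds reversibly to the aldehyde and elimination of dimethyl phosphate should give the (E)-enoate under thermodynamic control.

Step 4
Reactants: 6 methyl (E)-3-[2,4,6-tris(benzyloxy)-3-methylphenyl]prop-2-enoate
Product: 7 methyl 3-[2,4,6-tris(benzyloxy)-3-methylphenyl]propanoate
Conditions: NaBH4, NiCl2·6H2O (0.3 equiv), CH3OH/THF, 0 °C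
Reagents that add atoms: none
Why: Conjugate reduction by nickel boride formed in the flask, a reagent that saturates enoate double bonds and should leave aryl benzyl ethers and the ester untouched, unlike hydrogenation over palladium.

Step 5
Reactants: 7 methyl 3-[2,4,6-tris(benzyloxy)-3-methylphenyl]propanoate; 8 (E)-hex-4-en-3-one
Product: 11 methyl 3-methyl-5-oxo-2-{[2,4,6-tris(benzyloxy)-3-methylphenyl]methyl}heptanoate (racemic diastereomer mixture), via silyl ketene acetal 9 (not isolated), via silyl enol ether 10 (not isolated)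
Conditions: LiN(CH(CH3)2)2, THF, −78 °C; (CH3)3SiCl, −78 °C to rt; solvent switch to CH2Cl2; 8, Sc(OTf)3 (10 mol%), −78 to −20 °C; 1 M HCl, THF, 0 °C
Reagents that add atoms: none
Why: Mukaiyama–Michael addition, in which ketene acetal 9 should attack the β-carbon of the Lewis-acid-activated enone through an open transition state to form the C2–C3 bond and silyl enol ether 10, hydrolysed on work-up; the two new centres (C2 and C3 of ring A) form without control, which is acceptable because step 7 removes both.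

Step 6
Reactants: 11 methyl 3-methyl-5-oxo-2-{[2,4,6-tris(benzyloxy)-3-methylphenyl]methyl}heptanoate
Product: 13 rac-(5S,6R)-3-hydroxy-2,5-dimethyl-6-{[2,4,6-tris(benzyloxy)-3-methylphenyl]methyl}cyclohex-2-en-1-one (enol form of the 1,3-dione), via potassium enolate 12 (not isolated)
Conditions: KOC(CH3)3 (2.2 equiv), THF, 0 °C to rt; then 1 M HCl
Reagents that add atoms: none
Why: This is a Dieckmann-type intramolecular Claisen condensation of a δ-keto ester, the classical entry to 2-alkylcyclohexane-1,3-diones: tert-butoxide equilibrates the enolates of the ethyl ketone, and the one at C5 adds to the ester carbon C4 to give a tetrahedral alkoxide that expels methoxide. Ring A closes in a 6-(enolexo)-exo-trig mode, which is geometrically favoured. No stereocentre is created, since C5 ends as an sp2 carbon of the vinylogous acid; the centres at C2 and C3 are not controlled and need not be, because C3 can epimerise next to the new C4 carbonyl (trans expected) and both are lost in step 7. The selectivity required is the choice of enolate, and ring size secures it: the C1 enolate could reach the ester only through a four-membered ring and the ester enolate at C3 could reach the ketone only through a four-membered aldol, so both revert. The equilibrium should be pulled forward by deprotonation of the new 1,3-dione to the delocalised enolate 12, which is why more than one equivalent of base is used and acid is needed to release 13. The benzyl ethers and the free C5' position of ring B are inert to alkoxide.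

Step 7
Reactants: 13 rac-(5S,6R)-3-hydroxy-2,5-dimethyl-6-{[2,4,6-tris(benzyloxy)-3-methylphenyl]methyl}cyclohex-2-en-1-one
Product: 14 2,5-dimethyl-4-{[2,4,6-tris(benzyloxy)-3-methylphenyl]methyl}benzene-1,3-diol
Conditions: DDQ (1.05 equiv), 1,4-dioxane, 60–80 °C
Reagents that add atoms: none
Why: Quinone dehydrogenation of a cyclohexane-1,3-dione to a resorcinol; DDQ should abstract hydride from the dienol tautomer and proton loss with tautomerisation then gives the arene, erasing both sp3 centres, while one equivalent of oxidant limits further oxidation.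

Step 8
Reactants: 14 2,5-dimethyl-4-{[2,4,6-tris(benzyloxy)-3-methylphenyl]methyl}benzene-1,3-diol
Product: 16 2,4-dihydroxy-3,6-dimethyl-5-{[2,4,6-tris(benzyloxy)-3-formyl-5-methylphenyl]methyl}benzaldehyde, via bis-iminium dichloride 15 (not isolated)
Conditions: POCl3 (5 equiv), DMF, 0 to 50 °C; then H2O, 50 °C
Reagents that add atoms: N,N-dimethylformamide CN(C)C=O; water O
Why: Twofold Vilsmeier–Haack formylation; each ring has exactly one unsubstituted position (C1 of ring A, ortho and para to the two hydroxyls, and C5' of ring B, flanked by two benzyloxy groups), the weak chloroiminium electrophile should prefer these C–H sites over ipso attack, and aryl benzyl ethers tolerate the conditions.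

Step 9
Reactants: 16 2,4-dihydroxy-3,6-dimethyl-5-{[2,4,6-tris(benzyloxy)-3-formyl-5-methylphenyl]methyl}benzaldehyde
Product: 17 2-hydroxy-4-methoxy-3,6-dimethyl-5-{[2,4,6-tris(benzyloxy)-3-formyl-5-methylphenyl]methyl}benzaldehyde
Conditions: CH3I (1.1 equiv), K2CO3 (1.1 equiv), acetone, rt
Reagents that add atoms: iodomethane CI
Why: Williamson O-methylation made selective by chelation; O6–H is hydrogen-bonded to the C1 formyl group, whereas O4–H, para to that formyl group, is free and more acidic, so one equivalent of base and electrophile should methylate O4 only.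

Step 10
Reactants: 17 2-hydroxy-4-methoxy-3,6-dimethyl-5-{[2,4,6-tris(benzyloxy)-3-formyl-5-methylphenyl]methyl}benzaldehyde
Product: 18 1-[2-hydroxy-4-methoxy-3,6-dimethyl-5-({2,4,6-tris(benzyloxy)-3-(1-hydroxybutyl)-5-methylphenyl}methyl)phenyl]butan-1-ol (diastereomer mixture)
Conditions: CH3CH2CH2MgBr (5 equiv), THF, −20 to 0 °C; sat. aq. NH4Cl; used crude
Reagents that add atoms: propylmagnesium bromide CCC[Mg]Br
Why: Grignard 1,2-addition to both aldehydes after the first equivalent has deprotonated the phenol; the two carbinol centres form without control and are removed in step 11, and a neutral work-up should keep the ionisable benzylic alcohols intact.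

Step 11
Reactants: 18 1-[2-hydroxy-4-methoxy-3,6-dimethyl-5-({2,4,6-tris(benzyloxy)-3-(1-hydroxybutyl)-5-methylphenyl}methyl)phenyl]butan-1-ol
Product: 19 1-[2-hydroxy-4-methoxy-3,6-dimethyl-5-({2,4,6-tris(benzyloxy)-3-butanoyl-5-methylphenyl}methyl)phenyl]butan-1-one
Conditions: Dess–Martin periodinane (3 equiv), NaHCO3, CH2Cl2, 0 °C to rt
Reagents that add atoms: none
Why: Dess–Martin oxidation of both secondary benzylic alcohols to the aryl propyl ketones under buffered, non-acidic conditions; the single free phenol has both ortho positions and the para position substituted and should be tolerated.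

Step 12
Reactants: 19 1-[2-hydroxy-4-methoxy-3,6-dimethyl-5-({2,4,6-tris(benzyloxy)-3-butanoyl-5-methylphenyl}methyl)phenyl]butan-1-one
Product: 20 1-[5-({3-butanoyl-2,4,6-trihydroxy-5-methylphenyl}methyl)-2-hydroxy-4-methoxy-3,6-dimethylphenyl]butan-1-one (CNP0189103.0)
Conditions: H2 (1 atm), Pd on carbon, EtOAc/CH3OH, rt
Reagents that add atoms: none
Why: Catalytic hydrogenolysis of the three aryl benzyl ethers; the hydrogen-bonded aryl ketones, the aryl methyl ether and the diarylmethane bridge should survive at one atmosphere and room temperature, so the free triol of ring B appears only in the last step.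

**Compound list**

1 | 2-methylphloroglucinol (2-methylbenzene-1,3,5-triol) | Cc1c(O)cc(O)cc1O | starting material
2 | [(2,4,6-trihydroxy-3-methylphenyl)methylidene]dimethylammonium chloride | C[N+](C)=Cc1c(O)c(C)c(O)cc1O.[Cl-] | intermediate
3 | 2,4,6-trihydroxy-3-methylbenzaldehyde | O=Cc1c(O)c(C)c(O)cc1O | intermediate
4 | 2,4,6-tris(benzyloxy)-3-methylbenzaldehyde | O=Cc1c(OCc2ccccc2)c(C)c(OCc2ccccc2)cc1OCc1ccccc1 | intermediate
5 | trimethyl phosphonoacetate | COC(=O)CP(=O)(OC)OC | starting material
6 | methyl (E)-3-[2,4,6-tris(benzyloxy)-3-methylphenyl]prop-2-enoate | COC(=O)/C=C/c1c(OCc2ccccc2)c(C)c(OCc2ccccc2)cc1OCc1ccccc1 | intermediate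
7 | methyl 3-[2,4,6-tris(benzyloxy)-3-methylphenyl]propanoate | COC(=O)CCc1c(OCc2ccccc2)c(C)c(OCc2ccccc2)cc1OCc1ccccc1 | intermediate
8 | (E)-hex-4-en-3-one | C/C=C/C(=O)CC | starting material
9 | {[1-methoxy-3-(2,4,6-tris(benzyloxy)-3-methylphenyl)prop-1-en-1-yl]oxy}trimethylsilane (E/Z mixture) | COC(O[Si](C)(C)C)=CCc1c(OCc2ccccc2)c(C)c(OCc2ccccc2)cc1OCc1ccccc1 | intermediate
10 | methyl 3-methyl-5-(trimethylsilyloxy)-2-{[2,4,6-tris(benzyloxy)-3-methylphenyl]methyl}hept-4-enoate (isomer mixture) | CCC(O[Si](C)(C)C)=CC(C)C(Cc1c(OCc2ccccc2)c(C)c(OCc2ccccc2)cc1OCc1ccccc1)C(=O)OC | intermediate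
11 | methyl 3-methyl-5-oxo-2-{[2,4,6-tris(benzyloxy)-3-methylphenyl]methyl}heptanoate (racemic diastereomer mixture; the rac-(2R,3S) isomer is drawn) | CCC(=O)C[C@H](C)[C@@H](Cc1c(OCc2ccccc2)c(C)c(OCc2ccccc2)cc1OCc1ccccc1)C(=O)OC | intermediate
12 | potassium rac-(4R,5S)-2,5-dimethyl-3-oxo-4-{[2,4,6-tris(benzyloxy)-3-methylphenyl]methyl}cyclohex-1-en-1-olate | CC1=C([O-])C[C@H](C)[C@@H](Cc2c(OCc3ccccc3)c(C)c(OCc3ccccc3)cc2OCc2ccccc2)C1=O.[K+] | intermediate
13 | rac-(5S,6R)-3-hydroxy-2,5-dimethyl-6-{[2,4,6-tris(benzyloxy)-3-methylphenyl]methyl}cyclohex-2-en-1-one (trans; enol form of the 1,3-dione) | CC1=C(O)C[C@H](C)[C@@H](Cc2c(OCc3ccccc3)c(C)c(OCc3ccccc3)cc2OCc2ccccc2)C1=O | intermediate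
14 | 2,5-dimethyl-4-{[2,4,6-tris(benzyloxy)-3-methylphenyl]methyl}benzene-1,3-diol | Cc1c(O)cc(C)c(Cc2c(OCc3ccccc3)c(C)c(OCc3ccccc3)cc2OCc2ccccc2)c1O | intermediate
15 | bis(dimethyliminium) dichloride of dialdehyde 16 (C1 and C5' each carry CH=N(CH3)2+) | C[N+](C)=Cc1c(C)c(Cc2c(OCc3ccccc3)c(C)c(OCc3ccccc3)c(C=[N+](C)C)c2OCc2ccccc2)c(O)c(C)c1O.[Cl-].[Cl-] | intermediate
16 | 2,4-dihydroxy-3,6-dimethyl-5-{[2,4,6-tris(benzyloxy)-3-formyl-5-methylphenyl]methyl}benzaldehyde | O=Cc1c(C)c(Cc2c(OCc3ccccc3)c(C)c(OCc3ccccc3)c(C=O)c2OCc2ccccc2)c(O)c(C)c1O | intermediate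
17 | 2-hydroxy-4-methoxy-3,6-dimethyl-5-{[2,4,6-tris(benzyloxy)-3-formyl-5-methylphenyl]methyl}benzaldehyde | O=Cc1c(C)c(Cc2c(OCc3ccccc3)c(C)c(OCc3ccccc3)c(C=O)c2OCc2ccccc2)c(OC)c(C)c1O | intermediate
18 | 1-[2-hydroxy-4-methoxy-3,6-dimethyl-5-({2,4,6-tris(benzyloxy)-3-(1-hydroxybutyl)-5-methylphenyl}methyl)phenyl]butan-1-ol (diastereomer mixture) | CCCC(O)c1c(C)c(Cc2c(OCc3ccccc3)c(C)c(OCc3ccccc3)c(C(O)CCC)c2OCc2ccccc2)c(OC)c(C)c1O | intermediate
19 | 1-[2-hydroxy-4-methoxy-3,6-dimethyl-5-({2,4,6-tris(benzyloxy)-3-butanoyl-5-methylphenyl}methyl)phenyl]butan-1-one | CCCC(=O)c1c(C)c(Cc2c(OCc3ccccc3)c(C)c(OCc3ccccc3)c(C(=O)CCC)c2OCc2ccccc2)c(OC)c(C)c1O | intermediate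
20 | 1-[5-({3-butanoyl-2,4,6-trihydroxy-5-methylphenyl}methyl)-2-hydroxy-4-methoxy-3,6-dimethylphenyl]butan-1-one (CNP0189103.0; achiral) | CCCC(=O)c1c(C)c(Cc2c(O)c(C)c(O)c(C(=O)CCC)c2O)c(OC)c(C)c1O | target

**Step count**

Total: 12 steps. Longest linear sequence: 12 steps, from 2-methylphloroglucinol 1 to target 20.

**Steps most likely to fail**

1. Step 7 (dehydrogenation). Over-oxidation may occur: once ring A is aromatic the bridging methylene is benzylic to two electron-rich rings, so hydride abstraction there or quinone-methide formation from the new resorcinol could compete with the desired aromatisation. Fallback, setting out from 13: silylation with (CH3)3SiOSO2CF3 and N(CH2CH3)3 in CH2Cl2 at 0 °C should give trans-3,6-dimethyl-5-{[2,4,6-tris(benzyloxy)-3-methylphenyl]methyl}-2,4-bis(trimethylsilyloxy)cyclohexa-1,3-diene F1. Saegusa–Ito oxidation with Pd(OAc)2 in CH3CN at rt (palladation at C1, β-hydride elimination of the C2 hydrogen, tautomerisation) should then give 2,5-dimethyl-4-{[2,4,6-tris(benzyloxy)-3-methylphenyl]methyl}-3-(trimethylsilyloxy)phenol F2. Dilute HCl in THF on work-up frees the resorcinol, and the route is rejoined at 14.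

2. Step 8 (twofold formylation). Substitution at the crowded C5' of ring B may stay incomplete, and the acidic medium may cut the electron-rich diarylmethane bridge by ipso protonation or ipso attack. Fallback, setting out from 14, which treats ring A alone and acylates ring B last:
   - Magnesium-phenoxide-directed ortho-formylation (MgCl2, N(CH2CH3)3, paraformaldehyde, CH3CN, reflux) can reach only C1, because ring B has no free hydroxyl, and should give 2,4-dihydroxy-3,6-dimethyl-5-{[2,4,6-tris(benzyloxy)-3-methylphenyl]methyl}benzaldehyde F3.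
   - O4-methylation as in step 9 gives 2-hydroxy-4-methoxy-3,6-dimethyl-5-{[2,4,6-tris(benzyloxy)-3-methylphenyl]methyl}benzaldehyde F4.
   - CH3CH2CH2MgBr gives 1-(2-hydroxy-4-methoxy-3,6-dimethyl-5-{[2,4,6-tris(benzyloxy)-3-methylphenyl]methyl}phenyl)butan-1-ol F5.
   - Dess–Martin oxidation gives 1-(2-hydroxy-4-methoxy-3,6-dimethyl-5-{[2,4,6-tris(benzyloxy)-3-methylphenyl]methyl}phenyl)butan-1-one F6.
   - Hydrogenolysis (H2, Pd on carbon) gives 1-{2-hydroxy-4-methoxy-3,6-dimethyl-5-[(2,4,6-trihydroxy-3-methylphenyl)methyl]phenyl}butan-1-one F7.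
   - Friedel–Crafts acylation of the free phloroglucinol ring at its only open position C5' with butanoyl chloride and AlCl3 (CH2Cl2/nitrobenzene, 0 °C to rt) gives the target, so the fallback rejoins the route at 20.

3. Step 5 (Mukaiyama–Michael addition). Carbon–carbon bond formation next to the bulky arylmethyl group may be slow, so that 1,2-addition, enone oligomerisation or Lewis-acid loss of a benzyl ether competes. Fallback, setting out from 4, which uses a malonate as a reversible, self-correcting Michael donor: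
   - Knoevenagel condensation with dimethyl malonate (piperidine, acetic acid, toluene, reflux with water removal) gives dimethyl 2-{[2,4,6-tris(benzyloxy)-3-methylphenyl]methylidene}propanedioate F8.
   - NaBH4 (CH3OH/THF, 0 °C) reduces the alkylidene malonate to dimethyl 2-{[2,4,6-tris(benzyloxy)-3-methylphenyl]methyl}propanedioate F9.
   - NaOCH3 in CH3OH with 8 at reflux should give the Michael adduct dimethyl 2-(4-oxohexan-2-yl)-2-{[2,4,6-tris(benzyloxy)-3-methylphenyl]methyl}propanedioate F10.
   - Under the same conditions F10 closes by the same C4–C5 Claisen bond formation to methyl 4-hydroxy-3,6-dimethyl-2-oxo-1-{[2,4,6-tris(benzyloxy)-3-methylphenyl]methyl}cyclohex-3-ene-1-carboxylate F11.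
   - Aqueous NaOH, then HCl at 60 °C, gives 4-hydroxy-3,6-dimethyl-2-oxo-1-{[2,4,6-tris(benzyloxy)-3-methylphenyl]methyl}cyclohex-3-ene-1-carboxylic acid F12, which decarboxylates, and the route is rejoined at 13.

Further compounds
F1 | step 7 | trans-3,6-dimethyl-5-{[2,4,6-tris(benzyloxy)-3-methylphenyl]methyl}-2,4-bis(trimethylsilyloxy)cyclohexa-1,3-diene (racemic) | CC1=C(O[Si](C)(C)C)[C@H](Cc2c(OCc3ccccc3)c(C)c(OCc3ccccc3)cc2OCc2ccccc2)[C@@H](C)C=C1O[Si](C)(C)C
F2 | step 7 | 2,5-dimethyl-4-{[2,4,6-tris(benzyloxy)-3-methylphenyl]methyl}-3-(trimethylsilyloxy)phenol | Cc1c(O)cc(C)c(Cc2c(OCc3ccccc3)c(C)c(OCc3ccccc3)cc2OCc2ccccc2)c1O[Si](C)(C)C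
F3 | step 8 | 2,4-dihydroxy-3,6-dimethyl-5-{[2,4,6-tris(benzyloxy)-3-methylphenyl]methyl}benzaldehyde | O=Cc1c(C)c(Cc2c(OCc3ccccc3)c(C)c(OCc3ccccc3)cc2OCc2ccccc2)c(O)c(C)c1O
F4 | step 8 | 2-hydroxy-4-methoxy-3,6-dimethyl-5-{[2,4,6-tris(benzyloxy)-3-methylphenyl]methyl}benzaldehyde | O=Cc1c(C)c(Cc2c(OCc3ccccc3)c(C)c(OCc3ccccc3)cc2OCc2ccccc2)c(OC)c(C)c1O
F5 | step 8 | 1-(2-hydroxy-4-methoxy-3,6-dimethyl-5-{[2,4,6-tris(benzyloxy)-3-methylphenyl]methyl}phenyl)butan-1-ol (racemic) | CCCC(O)c1c(C)c(Cc2c(OCc3ccccc3)c(C)c(OCc3ccccc3)cc2OCc2ccccc2)c(OC)c(C)c1O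
F6 | step 8 | 1-(2-hydroxy-4-methoxy-3,6-dimethyl-5-{[2,4,6-tris(benzyloxy)-3-methylphenyl]methyl}phenyl)butan-1-one | CCCC(=O)c1c(C)c(Cc2c(OCc3ccccc3)c(C)c(OCc3ccccc3)cc2OCc2ccccc2)c(OC)c(C)c1O
F7 | step 8 | 1-{2-hydroxy-4-methoxy-3,6-dimethyl-5-[(2,4,6-trihydroxy-3-methylphenyl)methyl]phenyl}butan-1-one | CCCC(=O)c1c(C)c(Cc2c(O)c(C)c(O)cc2O)c(OC)c(C)c1O
F8 | step 5 | dimethyl 2-{[2,4,6-tris(benzyloxy)-3-methylphenyl]methylidene}propanedioate | COC(=O)C(=Cc1c(OCc2ccccc2)c(C)c(OCc2ccccc2)cc1OCc1ccccc1)C(=O)OC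
F9 | step 5 | dimethyl 2-{[2,4,6-tris(benzyloxy)-3-methylphenyl]methyl}propanedioate | COC(=O)C(Cc1c(OCc2ccccc2)c(C)c(OCc2ccccc2)cc1OCc1ccccc1)C(=O)OC
F10 | step 5 | dimethyl 2-(4-oxohexan-2-yl)-2-{[2,4,6-tris(benzyloxy)-3-methylphenyl]methyl}propanedioate (racemic) | CCC(=O)CC(C)C(Cc1c(OCc2ccccc2)c(C)c(OCc2ccccc2)cc1OCc1ccccc1)(C(=O)OC)C(=O)OC
F11 | step 5 | methyl 4-hydroxy-3,6-dimethyl-2-oxo-1-{[2,4,6-tris(benzyloxy)-3-methylphenyl]methyl}cyclohex-3-ene-1-carboxylate (diastereomer mixture) | COC(=O)C1(Cc2c(OCc3ccccc3)c(C)c(OCc3ccccc3)cc2OCc2ccccc2)C(C)CC(O)=C(C)C1=O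
F12 | step 5 | 4-hydroxy-3,6-dimethyl-2-oxo-1-{[2,4,6-tris(benzyloxy)-3-methylphenyl]methyl}cyclohex-3-ene-1-carboxylic acid (diastereomer mixture) | OC(=O)C1(Cc2c(OCc3ccccc3)c(C)c(OCc3ccccc3)cc2OCc2ccccc2)C(C)CC(O)=C(C)C1=O
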